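**Strategy.** The trimer is cut at both C4–C8 interflavan bonds into three benzyl-protected flavan units; only ring C of the upper epicatechin unit is built from scratch. A 2-alkoxy-1-(2-fluoroaryl)ethanone, with fluorine on the future C8a of ring A, undergoes a reagent-controlled syn boron aldol with 3,4-bis(benzyloxy)benzaldehyde, and the aldolate closes onto the fluoroarene in the same flask: C2–C3 and O1–C8a form together and C2 and C3 are set cis. The step exploits the ortho pair C4a/C8a of ring A: the C4 ketone on C4a acidifies C3, activates the C8a–F bond, and later becomes the C4 cation for the 4β→8 bond.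

Key step: step 4

Assumption: Z-enol borinates made with (−)-Ipc2BOTf are taken to add to the Si face of the aldehyde, as with simple ethyl ketones; if the other face were attacked, (+)-Ipc2BOTf would be used with no other change.

**Step 1**
Reactants: 1 1,3,5-trifluorobenzene
Product: 2 1,3-bis(benzyloxy)-5-fluorobenzene
Conditions: BnOH, NaH (2.1 equiv each), NMP, 0 → 80 °C
Reagents that add atoms: sodium benzyloxide, [Na+].[O-]Cc1ccccc1 (made from benzyl alcohol and NaH)
Why: Twofold SNAr of benzyloxide on the trifluoroarene, in which each C–F is activated by the meta fluorines and the third displacement is much slower once two alkoxy groups are in place.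

**Step 2**
Reactants: 3 2-chloro-N-methoxy-N-methylacetamide
Product: 4 N-methoxy-2-[(4-methoxybenzyl)oxy]-N-methylacetamide
Conditions: 4-methoxybenzyl alcohol, NaH, THF, 0 °C; then 3, Bu4NI (cat.), 0 °C → rt
Reagents that add atoms: sodium 4-methoxybenzyl oxide, [Na+].[O-]Cc1ccc(OC)cc1 (made from 4-methoxybenzyl alcohol and NaH)
Why: Williamson ether synthesis by SN2 displacement of the activated α-chloride, to which the Weinreb amide is inert.

**Step 3**
Reactants: 2 1,3-bis(benzyloxy)-5-fluorobenzene; 4 N-methoxy-2-[(4-methoxybenzyl)oxy]-N-methylacetamide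
Product: 6 1-[2,4-bis(benzyloxy)-6-fluorophenyl]-2-[(4-methoxybenzyl)oxy]ethan-1-one, via 2-lithio fluoroarene 5 (not isolated)
Conditions: n-BuLi, THF, −78 °C, 1 h; 4, −78 °C; aq NH4Cl at −78 °C
Reagents that add atoms: none
Why: Directed ortho-lithiation at the most acidic ring position, flanked by fluorine and a benzyloxy group, followed by Weinreb ketone synthesis in which the chelated tetrahedral adduct prevents over-addition; the temperature is held at −78 °C so that 5 does not lose LiF to the aryne.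

**Step 4**
Reactants: 6 1-[2,4-bis(benzyloxy)-6-fluorophenyl]-2-[(4-methoxybenzyl)oxy]ethan-1-one; 7 3,4-bis(benzyloxy)benzaldehyde
Product: 10 (2R,3S)-5,7-bis(benzyloxy)-2-[3,4-bis(benzyloxy)phenyl]-3-[(4-methoxybenzyl)oxy]chroman-4-one (2,3-cis), via Z-enol diisopinocampheylborinate 8 (not isolated), via syn-aldol borinate 9 (not isolated)
Conditions: (−)-Ipc2BOTf (1.3 equiv), i-Pr2NEt, CH2Cl2, −78 °C; 7, −78 → −20 °C; then KOt-Bu (3 equiv), 18-crown-6, THF, −78 → −30 °C; aq NH4Cl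
Reagents that add atoms: none
Why: (−)-Ipc2BOTf and i-Pr2NEt convert 6 into the Z-enol borinate 8, which adds to aldehyde 7 through a chair Zimmerman–Traxler transition state to the syn-aldolate 9 (C2–C3 bond); KOt-Bu then releases the C2 alkoxide from boron, and it attacks C8a, ipso to fluorine and ortho to the C4 ketone, with loss of fluoride through a Meisenheimer complex (O1–C8a bond). The closest known reaction types are the reagent-controlled syn-aldol reaction of Z-enol diisopinocampheylborinates and the intramolecular SNAr etherification of o-fluoroaryl ketones, here telescoped. Ring C closes in a 6-exo-trig addition–elimination. C2 is set by the isopinocampheyl ligands (Si-face attack on the aldehyde) and C3 by the Z-enolate geometry in the chair, which gives the syn aldol and hence the 2,3-cis ring; the SNAr step breaks no bond at either centre. The step needs kinetic control, that is ring closure faster than retro-aldol cleavage and than C3 epimerisation, which the low temperature, the ortho-acyl activation and the intramolecular six-membered closure should secure; chemoselectivity is secured because O3 is masked as the PMB ether, so only the C2 oxygen can cyclise, and fluoride is a far better leaving group than the C5 benzyloxy group.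

**Step 5**
Reactants: 10 (2R,3S)-5,7-bis(benzyloxy)-2-[3,4-bis(benzyloxy)phenyl]-3-[(4-methoxybenzyl)oxy]chroman-4-one
Product: 11 (2R,3S)-5,7-bis(benzyloxy)-2-[3,4-bis(benzyloxy)phenyl]-3-hydroxychroman-4-one (2,3-cis)
Conditions: DDQ (1.3 equiv), CH2Cl2/pH 7 phosphate buffer, 0 °C
Reagents that add atoms: none
Why: Oxidative cleavage of the PMB ether by DDQ (hydride abstraction, then hydrolysis of the oxocarbenium ion) under buffered neutral conditions, which should leave the benzyl aryl ethers and the base-sensitive cis C3 centre untouched.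

**Step 6**
Reactants: 11 (2R,3S)-5,7-bis(benzyloxy)-2-[3,4-bis(benzyloxy)phenyl]-3-hydroxychroman-4-one
Product: 12 (2R,3R,4R)-5,7-bis(benzyloxy)-2-[3,4-bis(benzyloxy)phenyl]chromane-3,4-diol (all-cis)
Conditions: NaBH4, THF/EtOH, −20 → 0 °C
Reagents that add atoms: none
Why: Hydride reduction of the C4 ketone by NaBH4, with axial delivery anti to the axial C3 hydroxyl expected to give the 3,4-cis alcohol; the C4 configuration is of no consequence because C4 is ionised in step 11.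

**Step 7**
Reactants: 13 (−)-epigallocatechin
Product: 14 5,7,3',4',5'-penta-O-benzyl-(−)-epigallocatechin
Conditions: BnBr (5.5 equiv), K2CO3, DMF, 0 °C → rt, under argon
Reagents that add atoms: benzyl bromide, BrCc1ccccc1
Why: Williamson O-benzylation of the five phenols, which are far more acidic than the C3 alcohol, with air excluded to protect the pyrogallol ring.

**Step 8**
Reactants: 14 5,7,3',4',5'-penta-O-benzyl-(−)-epigallocatechin
Product: 15 (2R,3R,4S)-5,7-bis(benzyloxy)-4-(2-hydroxyethoxy)-2-[3,4,5-tris(benzyloxy)phenyl]chroman-3-ol (4β ether)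
Conditions: DDQ (2 equiv), ethylene glycol (excess), DMAP, CH2Cl2, rt
Reagents that add atoms: ethylene glycol, OCCO
Why: DDQ-mediated benzylic C4–H oxidation (hydride abstraction to the cation stabilised by ring A) with capture by ethylene glycol trans to the C3 hydroxyl, giving the 4β ether.

**Step 9**
Reactants: 16 (+)-catechin
Product: 17 5,7,3',4'-tetra-O-benzyl-(+)-catechin
Conditions: BnBr (4.4 equiv), K2CO3, DMF, 0 °C → rt
Reagents that add atoms: benzyl bromide, BrCc1ccccc1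
Why: Williamson O-benzylation of the four phenols in preference to the C3 alcohol.

**Step 10**
Reactants: 15 4β-(2-hydroxyethoxy) epigallocatechin unit; 17 5,7,3',4'-tetra-O-benzyl-(+)-catechin (4 equiv)
Product: 18 nona-O-benzyl epigallocatechin-(4β→8)-catechin
Conditions: BF3·OEt2 (0.5 equiv), CH2Cl2, −78 → −30 °C
Reagents that add atoms: none
Why: Acid-promoted SN1 (Friedel–Crafts) interflavan coupling in which the C4 ether ionises to the benzylic cation and C8 of 17, its most nucleophilic position, attacks on the face trans to the C3 hydroxyl, setting C4 of the middle unit as 4β; the excess of 17 suppresses oligomerisation.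

**Step 11**
Reactants: 12 all-cis flavan-3,4-diol; 18 nona-O-benzyl epigallocatechin-(4β→8)-catechin (3 equiv, excess recovered)
Product: 19 trideca-O-benzyl epicatechin-(4β→8)-epigallocatechin-(4β→8)-catechin (triol)
Conditions: BF3·OEt2 (0.5 equiv), CH2Cl2, −78 → −30 °C, slow addition of 12
Reagents that add atoms: none
Why: The same SN1 (Friedel–Crafts) cation chemistry, in which 12 loses water at C4 and the cation is captured by C8 of the upper (epigallocatechin) unit of 18, the most nucleophilic free position, on the β face trans to the axial C3 hydroxyl, setting C4 of the top unit as 4β.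

**Step 12**
Reactants: 19 trideca-O-benzyl trimer triol; 20 3,4,5-tris(benzyloxy)benzoyl chloride (6 equiv used)
Product: 21 docosa-O-benzyl epicatechin-3-O-gallate-(4β→8)-epigallocatechin-3-O-gallate-(4β→8)-catechin-3-O-gallate
Conditions: 20 (6 equiv), DMAP, pyridine, CH2Cl2, rt → 40 °C
Reagents that add atoms: 3,4,5-tris(benzyloxy)benzoyl chloride, O=C(Cl)c1cc(OCc2ccccc2)c(OCc2ccccc2)c(OCc2ccccc2)c1 (this is compound 20 and three molecules of it are consumed)
Why: Threefold DMAP-catalysed acylation (nucleophilic catalysis through the acylpyridinium ion), in which each of the three secondary C3 hydroxyls of 19 takes up one 3,4,5-tris(benzyloxy)benzoyl group from a molecule of 20 with retention at C3; excess acid chloride and mild heating serve the two hydroxyls flanked by C4 aryl groups.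

**Step 13**
Reactants: 21 fully benzylated tris-gallate
Product: 22 epicatechin-3-O-gallate-(4β→8)-epigallocatechin-3-O-gallate-(4β→8)-catechin-3-O-gallate (target)
Conditions: H2 (1 atm), Pd(OH)2/C, THF/MeOH/H2O, rt
Reagents that add atoms: none
Why: Hydrogenolysis of all twenty-two benzyl ethers over Pd(OH)2/C under neutral conditions, which the gallate esters, the interflavan bonds and all stereocentres should survive.

**Compound list**

1 | 1,3,5-trifluorobenzene | Fc1cc(F)cc(F)c1 | starting material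
2 | 1,3-bis(benzyloxy)-5-fluorobenzene | Fc1cc(OCc2ccccc2)cc(OCc2ccccc2)c1 | intermediate
3 | 2-chloro-N-methoxy-N-methylacetamide | CON(C)C(=O)CCl | starting material
4 | N-methoxy-2-[(4-methoxybenzyl)oxy]-N-methylacetamide | CON(C)C(=O)COCc1ccc(OC)cc1 | intermediate
5 | [2,4-bis(benzyloxy)-6-fluorophenyl]lithium (not isolated) | [Li]c1c(F)cc(OCc2ccccc2)cc1OCc1ccccc1 | intermediate
6 | 1-[2,4-bis(benzyloxy)-6-fluorophenyl]-2-[(4-methoxybenzyl)oxy]ethan-1-one | COc1ccc(COCC(=O)c2c(F)cc(OCc3ccccc3)cc2OCc2ccccc2)cc1 | intermediate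
7 | 3,4-bis(benzyloxy)benzaldehyde | O=Cc1ccc(OCc2ccccc2)c(OCc2ccccc2)c1 | starting material
8 | (Z)-enol diisopinocampheylborinate of 6 (not isolated) | COc1ccc(CO/C=C(\OB([C@@H]2C[C@@H]3C[C@H]([C@H]2C)C3(C)C)[C@@H]2C[C@@H]3C[C@H]([C@H]2C)C3(C)C)c2c(F)cc(OCc3ccccc3)cc2OCc2ccccc2)cc1 | intermediate
9 | (2S,3R)-syn-aldol diisopinocampheylborinate (not isolated) | COc1ccc(CO[C@H](C(=O)c2c(F)cc(OCc3ccccc3)cc2OCc2ccccc2)[C@H](OB([C@@H]2C[C@@H]3C[C@H]([C@H]2C)C3(C)C)[C@@H]2C[C@@H]3C[C@H]([C@H]2C)C3(C)C)c2ccc(OCc3ccccc3)c(OCc3ccccc3)c2)cc1 | intermediate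
10 | (2R,3S)-5,7-bis(benzyloxy)-2-[3,4-bis(benzyloxy)phenyl]-3-[(4-methoxybenzyl)oxy]chroman-4-one | O=C1c2c(OCc3ccccc3)cc(OCc3ccccc3)cc2O[C@H](c2ccc(OCc3ccccc3)c(OCc3ccccc3)c2)[C@@H]1OCc1ccc(OC)cc1 | intermediate
11 | (2R,3S)-5,7-bis(benzyloxy)-2-[3,4-bis(benzyloxy)phenyl]-3-hydroxychroman-4-one | O=C1c2c(OCc3ccccc3)cc(OCc3ccccc3)cc2O[C@H](c2ccc(OCc3ccccc3)c(OCc3ccccc3)c2)[C@@H]1O | intermediate
12 | (2R,3R,4R)-5,7-bis(benzyloxy)-2-[3,4-bis(benzyloxy)phenyl]chromane-3,4-diol | O[C@@H]1c2c(OCc3ccccc3)cc(OCc3ccccc3)cc2O[C@H](c2ccc(OCc3ccccc3)c(OCc3ccccc3)c2)[C@@H]1O | intermediate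
13 | (−)-epigallocatechin, (2R,3R) | O[C@@H]1Cc2c(O)cc(O)cc2O[C@@H]1c1cc(O)c(O)c(O)c1 | starting material
14 | 5,7,3',4',5'-penta-O-benzyl-(−)-epigallocatechin | O[C@@H]1Cc2c(OCc3ccccc3)cc(OCc3ccccc3)cc2O[C@@H]1c1cc(OCc2ccccc2)c(OCc2ccccc2)c(OCc2ccccc2)c1 | intermediate
15 | (2R,3R,4S)-5,7-bis(benzyloxy)-4-(2-hydroxyethoxy)-2-[3,4,5-tris(benzyloxy)phenyl]chroman-3-ol | O[C@@H]1[C@@H](OCCO)c2c(OCc3ccccc3)cc(OCc3ccccc3)cc2O[C@@H]1c1cc(OCc2ccccc2)c(OCc2ccccc2)c(OCc2ccccc2)c1 | intermediate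
16 | (+)-catechin, (2R,3S) | Oc1cc(O)c2c(c1)O[C@H](c1ccc(O)c(O)c1)[C@@H](O)C2 | starting material
17 | 5,7,3',4'-tetra-O-benzyl-(+)-catechin | O(Cc1ccccc1)c1cc(OCc2ccccc2)c2c(c1)O[C@H](c1ccc(OCc3ccccc3)c(OCc3ccccc3)c1)[C@@H](O)C2 | intermediate
18 | nona-O-benzyl epigallocatechin-(4β→8)-catechin | O[C@@H]1[C@@H](c2c(OCc5ccccc5)cc(OCc5ccccc5)c3c2O[C@H](c2ccc(OCc5ccccc5)c(OCc5ccccc5)c2)[C@@H](O)C3)c2c(OCc5ccccc5)cc(OCc5ccccc5)cc2O[C@@H]1c1cc(OCc5ccccc5)c(OCc5ccccc5)c(OCc5ccccc5)c1 | intermediate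
19 | trideca-O-benzyl epicatechin-(4β→8)-epigallocatechin-(4β→8)-catechin | O[C@@H]1[C@@H](c2c(OCc5ccccc5)cc(OCc5ccccc5)c3c2O[C@H](c2ccc(OCc5ccccc5)c(OCc5ccccc5)c2)[C@@H](O)C3)c2c(OCc5ccccc5)cc(OCc5ccccc5)c([C@H]3c4c(OCc5ccccc5)cc(OCc5ccccc5)cc4O[C@H](c4ccc(OCc5ccccc5)c(OCc5ccccc5)c4)[C@@H]3O)c2O[C@@H]1c1cc(OCc5ccccc5)c(OCc5ccccc5)c(OCc5ccccc5)c1 | intermediate
20 | 3,4,5-tris(benzyloxy)benzoyl chloride | O=C(Cl)c1cc(OCc2ccccc2)c(OCc2ccccc2)c(OCc2ccccc2)c1 | starting material
21 | docosa-O-benzyl tris-gallate of the trimer | O=C(O[C@@H]1[C@@H](c2c(OCc5ccccc5)cc(OCc5ccccc5)c3c2O[C@H](c2ccc(OCc5ccccc5)c(OCc5ccccc5)c2)[C@@H](OC(=O)c6cc(OCc5ccccc5)c(OCc5ccccc5)c(OCc5ccccc5)c6)C3)c2c(OCc5ccccc5)cc(OCc5ccccc5)c([C@H]3c4c(OCc5ccccc5)cc(OCc5ccccc5)cc4O[C@H](c4ccc(OCc5ccccc5)c(OCc5ccccc5)c4)[C@@H]3OC(=O)c6cc(OCc5ccccc5)c(OCc5ccccc5)c(OCc5ccccc5)c6)c2O[C@@H]1c1cc(OCc5ccccc5)c(OCc5ccccc5)c(OCc5ccccc5)c1)c6cc(OCc5ccccc5)c(OCc5ccccc5)c(OCc5ccccc5)c6 | intermediate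
22 | epicatechin-3-O-gallate-(4β→8)-epigallocatechin-3-O-gallate-(4β→8)-catechin-3-O-gallate | O=C(O[C@@H]1[C@@H](c2c(O)cc(O)c3c2O[C@H](c2ccc(O)c(O)c2)[C@@H](OC(=O)c2cc(O)c(O)c(O)c2)C3)c2c(O)cc(O)c([C@H]3c4c(O)cc(O)cc4O[C@H](c4ccc(O)c(O)c4)[C@@H]3OC(=O)c3cc(O)c(O)c(O)c3)c2O[C@@H]1c1cc(O)c(O)c(O)c1)c1cc(O)c(O)c(O)c1 | target

**Step count.** 13 steps in total. The longest linear sequence is 8 steps (steps 1, 3, 4, 5, 6, 11, 12, 13).

**Steps most likely to fail**

Step 4. The liberated C2 alkoxide may undergo retro-aldol cleavage before it closes the ring, which would erode both the syn configuration and the enantiomeric purity, and excess base may epimerise C3 of the product. Fallback, from 6: the same boron aldol is run, but the aldolate 9 is reduced in the flask with LiBH4 (aldol–reduction), which removes the ketone and with it the retro-aldol pathway, to give the syn,syn-1,3-diol (1S,2S,3R)-1-[2,4-bis(benzyloxy)-6-fluorophenyl]-3-[3,4-bis(benzyloxy)phenyl]-2-[(4-methoxybenzyl)oxy]propane-1,3-diol F1. KH in DMF then closes ring C by SNAr on the now unactivated fluoroarene to the 3-O-PMB flavan-4-ol F2, and Dess–Martin oxidation of the C4 alcohol returns the route to 10. This trades the single operation for stereochemical security.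

Step 11. The C4 cation of 12 may be captured by C8 of another molecule of 12 (self-condensation and oligomerisation) or by a C6 position of 18 instead of C8 of its upper unit. Fallback, from 12: NBS bromination at C8 gives the bromo-capped electrophile (2R,3R,4R)-5,7-bis(benzyloxy)-2-[3,4-bis(benzyloxy)phenyl]-8-bromochromane-3,4-diol F3, which cannot oligomerise through C8. Union with 18 under the same acid promotion gives the 8-bromo trimer triol F4, and threefold acylation with 20 gives the 8-bromo tris-gallate F5. The bromine is removed together with the benzyl groups in the closing hydrogenolysis (H2, Pd(OH)2/C, Et3N), so the route comes back at 22.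

Step 12. Acylation may stop short of the triester, because the C3 hydroxyls of the upper and middle units are flanked by C4 aryl groups. Fallback, from 11 and 18: the gallates are installed before the last union. Acylation of 11 with 20 gives the 3-O-galloyl flavanone F6, and NaBH4 reduction gives the 3-O-galloyl flavan-4-ol F7. Separately, 18 is acylated twice with 20 to the dimer digallate F8. BF3·OEt2-promoted union of F7 with F8, in which the C3 ester assists ionisation and enforces the 3,4-trans bond, delivers 21 directly.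

**Further compounds**

F1 | step 4 | (1S,2S,3R)-1-[2,4-bis(benzyloxy)-6-fluorophenyl]-3-[3,4-bis(benzyloxy)phenyl]-2-[(4-methoxybenzyl)oxy]propane-1,3-diol | O[C@@H](c1c(F)cc(OCc2ccccc2)cc1OCc1ccccc1)[C@@H](OCc1ccc(OC)cc1)[C@H](O)c1ccc(OCc2ccccc2)c(OCc2ccccc2)c1
F2 | step 4 | (2R,3R,4S)-5,7-bis(benzyloxy)-2-[3,4-bis(benzyloxy)phenyl]-3-[(4-methoxybenzyl)oxy]chroman-4-ol | O[C@H]1c2c(OCc3ccccc3)cc(OCc3ccccc3)cc2O[C@H](c2ccc(OCc3ccccc3)c(OCc3ccccc3)c2)[C@@H]1OCc1ccc(OC)cc1
F3 | step 11 | (2R,3R,4R)-5,7-bis(benzyloxy)-2-[3,4-bis(benzyloxy)phenyl]-8-bromochromane-3,4-diol | O[C@@H]1c2c(OCc3ccccc3)cc(OCc3ccccc3)c(Br)c2O[C@H](c2ccc(OCc3ccccc3)c(OCc3ccccc3)c2)[C@@H]1O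
F4 | step 11 | 8-bromo (upper unit) trideca-O-benzyl trimer triol | O[C@@H]1[C@@H](c2c(OCc5ccccc5)cc(OCc5ccccc5)c3c2O[C@H](c2ccc(OCc5ccccc5)c(OCc5ccccc5)c2)[C@@H](O)C3)c2c(OCc5ccccc5)cc(OCc5ccccc5)c([C@H]3c4c(OCc5ccccc5)cc(OCc5ccccc5)c(Br)c4O[C@H](c4ccc(OCc5ccccc5)c(OCc5ccccc5)c4)[C@@H]3O)c2O[C@@H]1c1cc(OCc5ccccc5)c(OCc5ccccc5)c(OCc5ccccc5)c1
F5 | step 11 | 8-bromo (upper unit) docosa-O-benzyl tris-gallate | O=C(O[C@@H]1[C@@H](c2c(OCc5ccccc5)cc(OCc5ccccc5)c3c2O[C@H](c2ccc(OCc5ccccc5)c(OCc5ccccc5)c2)[C@@H](OC(=O)c6cc(OCc5ccccc5)c(OCc5ccccc5)c(OCc5ccccc5)c6)C3)c2c(OCc5ccccc5)cc(OCc5ccccc5)c([C@H]3c4c(OCc5ccccc5)cc(OCc5ccccc5)c(Br)c4O[C@H](c4ccc(OCc5ccccc5)c(OCc5ccccc5)c4)[C@@H]3OC(=O)c6cc(OCc5ccccc5)c(OCc5ccccc5)c(OCc5ccccc5)c6)c2O[C@@H]1c1cc(OCc5ccccc5)c(OCc5ccccc5)c(OCc5ccccc5)c1)c6cc(OCc5ccccc5)c(OCc5ccccc5)c(OCc5ccccc5)c6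
F6 | step 12 | (2R,3S)-5,7-bis(benzyloxy)-2-[3,4-bis(benzyloxy)phenyl]-4-oxochroman-3-yl 3,4,5-tris(benzyloxy)benzoate | O=C1c2c(OCc3ccccc3)cc(OCc3ccccc3)cc2O[C@H](c2ccc(OCc3ccccc3)c(OCc3ccccc3)c2)[C@@H]1OC(=O)c1cc(OCc2ccccc2)c(OCc2ccccc2)c(OCc2ccccc2)c1
F7 | step 12 | (2R,3R,4R)-5,7-bis(benzyloxy)-2-[3,4-bis(benzyloxy)phenyl]-4-hydroxychroman-3-yl 3,4,5-tris(benzyloxy)benzoate | O[C@@H]1c2c(OCc3ccccc3)cc(OCc3ccccc3)cc2O[C@H](c2ccc(OCc3ccccc3)c(OCc3ccccc3)c2)[C@@H]1OC(=O)c1cc(OCc2ccccc2)c(OCc2ccccc2)c(OCc2ccccc2)c1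
F8 | step 12 | benzylated epigallocatechin-3-O-gallate-(4β→8)-catechin-3-O-gallate | O=C(O[C@@H]1[C@@H](c2c(OCc5ccccc5)cc(OCc5ccccc5)c3c2O[C@H](c2ccc(OCc5ccccc5)c(OCc5ccccc5)c2)[C@@H](OC(=O)c6cc(OCc5ccccc5)c(OCc5ccccc5)c(OCc5ccccc5)c6)C3)c2c(OCc5ccccc5)cc(OCc5ccccc5)cc2O[C@@H]1c1cc(OCc5ccccc5)c(OCc5ccccc5)c(OCc5ccccc5)c1)c6cc(OCc5ccccc5)c(OCc5ccccc5)c(OCc5ccccc5)c6
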